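## Structural features

Compound 14 is a single benzene ring with all six positions substituted: a methyl ester at C1, hydroxyls at C2 and C4, 3-methylbut-2-enyl (prenyl) chains at C3 and C5, and a 2-phenylethyl chain at C6, which ends in an unfunctionalized phenyl ring. There is no stereocentre and no alkene geometry to control, because both side-chain alkenes end in geminal methyl groups. The fragile elements are the two trisubstituted alkenes ortho to phenolic hydroxyls (acids close them to 2,2-dimethylchromans; oxidants and electrophiles attack them), the electron-rich resorcinol nucleus (air oxidation as the phenoxide), and the doubly ortho-substituted salicylate ester. The real difficulty is regiochemical: six different neighbours must stand in a fixed order, and stepwise substitution of a resorcinol would have to win several C- versus O-alkylation and positional contests, ending with the carboxyl group at the most crowded carbon. The key step uses the fact that C6 (phenethyl), C1 (ester), C2 (oxygen) and C3 (prenyl) reproduce C6, C5, C4 and C3 of a 4-oxygenated 2-pyrone-5-carboxylate. The remaining pair, C4 (hydroxyl) and C5 (prenyl), is a carboxyl carbon and its α-carbon, that is, a ketene acetal. The electrophilic end of the pyrone and the nucleophilic carbon of the ketene acetal are the two atoms that become C6 and C5 of the arene, so polarity alone fixes the substitution pattern.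

## Logic of the disconnections

14 ⇒ 13. Only the acetyl–oxygen bond at C2 is cut. This oxygen comes from the 4-oxygen of a pyrone that must stay electron-poor and non-acidic during ring construction, and an acyl group does both and still comes off without acid. The cut gives no skeletal simplification. It demands a forward cleavage that spares the methyl ester and both alkenes, which mild basic methanolysis of a phenyl ester provides.

13 ⇒ 6 + 9. The arene bonds C3–C4 and C5–C6 are cut, a CO2 bridge is restored between C3 and C6, and a silanol is added back across C4–C5. The hexasubstituted ring is thereby split into a four-carbon lactone diene (C6, C1, C2, C3 with their substituents, in 6) and a two-carbon ketene acetal (C4, C5, in 9). This is the largest gain of the route, since all six substituents are placed by the connectivity of two small fragments. The forward step must join two fully substituted diene termini to a trisubstituted alkene in one orientation, at a temperature that 9 and the enol acetate of 6 survive.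

6 ⇒ 5. The O–acetyl bond at the pyrone 4-oxygen is cut. The free vinylogous acid 5 would protonate 9 or be silylated by it, giving an electron-rich diene; the acetate prevents both. The forward acylation must go to oxygen, which is assured because C3 is already substituted.

5 ⇒ 3 + 4. The bond between pyrone C3 and the prenyl CH2 is cut. Attaching the prenyl group after the pyrone is made means the acid-releasing ring synthesis is never run on a compound with an acid-sensitive alkene, and the pyrone then comes from unsubstituted catalogue materials. The forward step must alkylate carbon and not oxygen, at the primary allyl terminus, and only once. A reversible palladium-catalysed allylation addresses the first two demands and stoichiometry the third.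

3 ⇒ 1 + 2. The pyrone bonds C4–C5 and O1–C2 are cut. Compound 1 already holds the ester carbon, C5, C6 and the whole phenethyl chain; 2 supplies C2, C3 and C4. The forward condensation needs C-acylation at the doubly activated methylene of 1, O-acylation through the ketone enol, and one-to-one stoichiometry so that 3 is not acylated again.

9 ⇒ 7. The two O–Si bonds are cut. Acid 7 holds the C4 carboxyl carbon, C5 and the second prenyl group at the correct oxidation level. Two identical silyl groups are chosen so that loss of either silyloxy group on aromatization leaves the same phenol silyl ether. The forward step must silylate both oxygens and not the α-carbon, and must be worked up without water.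

## Other disconnections considered

Alternative 1: The ring is cut at C2–C3, C4–C5 and C1–C2, leading to the diazo enone 4-diazo-7-methyl-2-(2-phenylethyl)octa-1,6-dien-3-one A1 and the siloxyalkyne triisopropyl[(5-methylhex-4-en-1-yn-1-yl)oxy]silane A2. Irradiation of A1 would trigger a Wolff rearrangement to a vinylketene, which adds A2 in a (2+2) manner. The cyclobutenone would open to a dienylketene and close by six-electron electrocyclization to 2,4-bis(3-methylbut-2-enyl)-5-(2-phenylethyl)-3-(triisopropylsilyloxy)phenol A3, a Danheiser benzannulation.
- In favour: the regiochemistry follows from ketene/ynol ether polarity. Every ring-forming event after the first addition is intramolecular and pericyclic, so crowding should be tolerated better than in the bimolecular cycloaddition of step 5; on this point the alternative is the better plan. The two oxygens of A3 emerge differentiated, which equals the acetate/hydroxyl differentiation in 13.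
- Against: A3 has hydrogen at C1. The carboxyl carbon would still have to be introduced at the most hindered position (ortho-formylation, oxidation of the aldehyde beside two electron-rich alkenes, esterification) before desilylation. That is four operations against the single deacetylation of 13.
- Against: A1, with its substituted diazo carbon, needs a deacylative diazo transfer, and A2 needs an ynolate silylation, so both partners are longer to make and less robust than 6 and 9. Irradiation must also spare two prenyl alkenes that can add to ketenes.
- Comparison: on structure the chosen plan is ahead because its key step delivers all six substituents including the ester, which A3 lacks. On mechanism the alternative is the more forgiving. On step count it is clearly longer.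

Alternative 2: Only the C1–C6 bond is cut, giving the open-chain 2,2-dimethyl-6-[1,3-bis(3-methylbut-2-enyl)-2,4-dioxo-6-phenylhexyl]-4H-1,3-dioxin-4-one A4, which holds all six ring carbons in one chain. Triethylamine would promote aldol addition of the dioxinone α-carbon of A4 to the terminal ketone. Dehydration and enolization would give 7-hydroxy-2,2-dimethyl-6,8-bis(3-methylbut-2-enyl)-5-(2-phenylethyl)-4H-1,3-benzodioxin-4-one A5, and methanolysis of the dioxinone ring of A5 would give 14.
- In favour: the closure is intramolecular, runs near room temperature under weak base and mirrors polyketide biosynthesis. It is mechanistically gentler and probably the more dependable ring-forming event; here the alternative is the better. A5, like 13, carries every substituent and is one step from 14; here the two are equal.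
- Against: the burden moves to A4, a 1,3,5-tricarbonyl chain with two α-prenyl branches that would exist as a mixture of enol and diastereomeric forms. Its assembly needs iterative Claisen acylations and two site-selective C-prenylations (or palladium-mediated prenyl migrations), each with C- versus O-alkylation and over-alkylation problems. The branched chain also offers competing cyclization modes through enol oxygen.
- Comparison: more steps are expected to reach A4 than the three to 6 and one to 9, although the last two steps of the alternative, from A4 through A5 to 14, are the safer ones.

Alternative 3: The ring is kept and the substituent bonds C6–CH2 and C1–CO2Me are cut, leading to 1-chloro-3,5-bis(methoxymethoxy)-2,4-bis(3-methylbut-2-enyl)benzene A6. Lithium 2,2,6,6-tetramethylpiperidide would remove the single ring hydrogen of A6, which lies between chlorine and an acetal oxygen, and loss of LiCl would give the aryne. The Grignard reagent 2-phenylethylmagnesium bromide A7 would add at C6, placing the carbanion at C1 next to the inductively stabilizing oxygen. The electrophile methyl chloroformate A8 would trap C1 to give methyl 2,4-bis(methoxymethoxy)-3,5-bis(3-methylbut-2-enyl)-6-(2-phenylethyl)benzoate A9, and cleavage of the two acetals of A9 would give 14.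
- In favour: no ring has to be built, the two most awkward neighbouring substituents arrive in one three-component operation that leads directly to A9, and the orientation of nucleophilic addition to 3-alkoxyarynes is well established. The step count (protection, two prenylations, key step, deprotection) is about equal to that of the chosen plan.
- Against: A6 itself needs two regioselective C-prenylations of a chlororesorcinol diether, the second at a carbon whose lithiation next to chlorine can itself start aryne formation. The Grignard reagent A7 must attack an aryne carbon flanked by a prenyl group, and the crowded arylmagnesium intermediate must compete with excess A7 for A8.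
- Against: removal of the two methoxymethyl groups of A9 needs acid, the condition under which ortho-prenyl phenols cyclize to chromans, whereas 13 is unmasked with carbonate in methanol.
- Comparison: structurally the plans are equal, since A9 and 13 both hold the whole skeleton. Mechanistically the chosen plan has one regiochemical question answered by polarity and the alternative has several. The end-game of the chosen plan, from 13, is safer than that from A9.

Key step: step 5

## Route

Assumption: compounds 1, 2, 4 and 7 are bought. The atom mapping of 6 and 9 onto 14 is consistent: pyrone C6, C5, C4 and C3 become arene C6, C1, C2 and C3, and the two ketene acetal carbons become C5 and C4. The prenyl group of the pyrone is attached after ring formation so that no prenyl alkene meets hydrogen chloride. Compound 9 is used in excess because the trimethylsilanol released on aromatization consumes ketene acetal.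

Step 1
Reactants: 1 methyl 3-oxo-5-phenylpentanoate; 2 malonyl dichloride
Product: 3 methyl 4-hydroxy-2-oxo-6-(2-phenylethyl)-2H-pyran-5-carboxylate
Conditions: 2 (1.0 equiv), CH2Cl2, 0 → 40 °C, Ar sweep
Reagents that add atoms: none
Why: Known 4-hydroxy-2-pyrone synthesis by double acylation of a β-keto ester with malonyl dichloride: the activated methylene of 1 is C-acylated, the second acyl chloride acylates the ketone enol oxygen, and the product settles as the 4-hydroxy-2-pyrone tautomer. No acid-sensitive group is present while hydrogen chloride is released, and one equivalent of 2 keeps 3 from being acylated again.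

Step 2
Reactants: 3 methyl 4-hydroxy-2-oxo-6-(2-phenylethyl)-2H-pyran-5-carboxylate; 4 3-methylbut-2-enyl acetate (prenyl acetate)
Product: 5 methyl 4-hydroxy-3-(3-methylbut-2-enyl)-2-oxo-6-(2-phenylethyl)-2H-pyran-5-carboxylate
Conditions: 4 (1.0 equiv), Pd(PPh3)4 (5 mol %), Et3N (1.1 equiv), THF, 50 °C
Reagents that add atoms: none
Why: Tsuji–Trost allylation: zerovalent palladium ionizes 4 to the 1,1-dimethylallyl complex, and the soft pyronate from the vinylogous acid 3 attacks the unhindered CH2 terminus through C3, its only nucleophilic carbon. Any O-prenyl ether is re-ionized by the catalyst and funnels to the C-prenyl product, and one equivalent of 4 limits double allylation.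

Step 3
Reactants: 5 methyl 4-hydroxy-3-(3-methylbut-2-enyl)-2-oxo-6-(2-phenylethyl)-2H-pyran-5-carboxylate
Product: 6 methyl 4-acetoxy-3-(3-methylbut-2-enyl)-2-oxo-6-(2-phenylethyl)-2H-pyran-5-carboxylate
Conditions: Ac2O (1.5 equiv), pyridine, 0 → 23 °C
Reagents that add atoms: acetic anhydride, CC(=O)OC(C)=O
Why: O-Acylation of a vinylogous carboxylic acid; C3 is fully substituted, so no oxygen-to-carbon acyl shift can follow. The acetate keeps the diene electron-poor and removes the acidic proton that would destroy 9.

Step 4
Reactants: 7 5-methylhex-4-enoic acid
Product: 9 5-methyl-1,1-bis(trimethylsilyloxy)hexa-1,4-diene, via dilithium enediolate 8 (not isolated)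
Conditions: LiN(iPr)2 (2.2 equiv), THF, −78 → 0 °C; Me3SiCl (2.5 equiv), −78 → 23 °C; pentane, filtration under Ar, distillation
Reagents that add atoms: chlorotrimethylsilane, C[Si](C)(C)Cl
Why: Double deprotonation of a carboxylic acid to its enediolate and O,O-disilylation (ketene bis(silyl) acetal formation); silicon goes to the hard oxygen centres at low temperature. The acetal carbon carries two identical silyloxy groups, so no alkene isomers arise, and the non-aqueous isolation protects the product from hydrolysis.

Step 5
Reactants: 6 methyl 4-acetoxy-3-(3-methylbut-2-enyl)-2-oxo-6-(2-phenylethyl)-2H-pyran-5-carboxylate; 9 5-methyl-1,1-bis(trimethylsilyloxy)hexa-1,4-diene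
Product: 13 methyl 2-acetoxy-4-hydroxy-3,5-bis(3-methylbut-2-enyl)-6-(2-phenylethyl)benzoate, via bridged lactone cycloadduct 10 (not isolated), via cyclohexadiene ketal 11 (not isolated), via aryl trimethylsilyl ether 12 (not isolated)
Conditions: 9 (3 equiv), toluene, 120 °C, sealed tube, Ar; then THF/aq. citric acid, 23 °C
Reagents that add atoms: none
Why: Inverse-electron-demand Diels–Alder reaction of a 2-pyrone-5-carboxylate with a ketene acetal followed by cycloreversion; the closest known type is the conversion of coumalate-type pyrones and 1,1-dialkoxyethenes into alkoxybenzoates. The HOMO of 9 meets the LUMO of 6, lowered by the lactone carbonyl, the C5 ester and the acetoxy group; bonding may be concerted and asynchronous, or a Mukaiyama–Michael addition followed by closure onto the silyloxycarbenium ion, and both paths give bridged lactone 10. Retro-(4+2) loss of CO2 from 10 gives cyclohexadiene 11, 1,2-elimination of trimethylsilanol across C4–C5 gives aryl silyl ether 12, and the mildly acidic work-up hydrolyses 12 to 13. The benzene ring is closed by intermolecular (4+2) cycloaddition, pyrone C3 to C6 supplying four ring atoms and the ketene acetal two, with formation of the arene bonds C3–C4 and C5–C6. The stereocentres of 10 and 11 are erased on aromatization, so no stereocontrol is needed. The selectivity required is regiochemical: pyrone C6, β to the ester and at the far end of the dienyl lactone, is the most electrophilic terminus and takes the nucleophilic CH carbon of 9, so the hydroxyl ends up para to the ester and the new prenyl group next to the phenethyl chain. Chemoselectivity rests on the prenyl alkenes being electronically unactivated and on both acetal oxygens carrying the same silyl group, so either elimination gives the same phenol.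

Step 6
Reactants: 13 methyl 2-acetoxy-4-hydroxy-3,5-bis(3-methylbut-2-enyl)-6-(2-phenylethyl)benzoate
Product: 14 methyl 2,4-dihydroxy-3,5-bis(3-methylbut-2-enyl)-6-(2-phenylethyl)benzoate
Conditions: K2CO3 (1.5 equiv), degassed MeOH, 0 → 23 °C; aq. NH4Cl
Reagents that add atoms: none
Why: Base-mediated methanolysis (transesterification) of an aryl acetate; phenoxide is a far better leaving group than the alkoxide of the hindered methyl benzoate, whose exchange with methanol is degenerate anyway. The non-acidic conditions spare the ortho-prenyl phenol units from chroman formation.

## Compound list

1 | methyl 3-oxo-5-phenylpentanoate | COC(=O)CC(=O)CCc1ccccc1 | starting material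
2 | malonyl dichloride (propanedioyl dichloride) | O=C(Cl)CC(=O)Cl | starting material
3 | methyl 4-hydroxy-2-oxo-6-(2-phenylethyl)-2H-pyran-5-carboxylate | COC(=O)C1=C(CCc2ccccc2)OC(=O)C=C1O | intermediate
4 | 3-methylbut-2-enyl acetate (prenyl acetate) | CC(=O)OCC=C(C)C | starting material
5 | methyl 4-hydroxy-3-(3-methylbut-2-enyl)-2-oxo-6-(2-phenylethyl)-2H-pyran-5-carboxylate | COC(=O)C1=C(CCc2ccccc2)OC(=O)C(CC=C(C)C)=C1O | intermediate
6 | methyl 4-acetoxy-3-(3-methylbut-2-enyl)-2-oxo-6-(2-phenylethyl)-2H-pyran-5-carboxylate | COC(=O)C1=C(CCc2ccccc2)OC(=O)C(CC=C(C)C)=C1OC(C)=O | intermediate
7 | 5-methylhex-4-enoic acid | CC(C)=CCCC(=O)O | starting material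
8 | dilithium 5-methylhexa-1,4-diene-1,1-bis(olate) (enediolate of 7) | [Li+].[Li+].CC(C)=CCC=C([O-])[O-] | intermediate
9 | 5-methyl-1,1-bis(trimethylsilyloxy)hexa-1,4-diene | C[Si](C)(C)OC(O[Si](C)(C)C)=CCC=C(C)C | intermediate
10 | methyl 5-acetoxy-4,7-bis(3-methylbut-2-enyl)-3-oxo-1-(2-phenylethyl)-8,8-bis(trimethylsilyloxy)-2-oxabicyclo[2.2.2]oct-5-ene-6-carboxylate (racemic, C7 configuration uncontrolled, transient) | CC(C)=CCC1C2(CCc3ccccc3)OC(=O)C(CC=C(C)C)(C(OC(C)=O)=C2C(=O)OC)C1(O[Si](C)(C)C)O[Si](C)(C)C | intermediate
11 | methyl 6-acetoxy-3,5-bis(3-methylbut-2-enyl)-2-(2-phenylethyl)-4,4-bis(trimethylsilyloxy)cyclohexa-1,5-diene-1-carboxylate (racemic, transient) | COC(=O)C1=C(CCc2ccccc2)C(CC=C(C)C)C(O[Si](C)(C)C)(O[Si](C)(C)C)C(CC=C(C)C)=C1OC(C)=O | intermediate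
12 | methyl 2-acetoxy-3,5-bis(3-methylbut-2-enyl)-6-(2-phenylethyl)-4-(trimethylsilyloxy)benzoate | COC(=O)c1c(OC(C)=O)c(CC=C(C)C)c(O[Si](C)(C)C)c(CC=C(C)C)c1CCc1ccccc1 | intermediate
13 | methyl 2-acetoxy-4-hydroxy-3,5-bis(3-methylbut-2-enyl)-6-(2-phenylethyl)benzoate | COC(=O)c1c(OC(C)=O)c(CC=C(C)C)c(O)c(CC=C(C)C)c1CCc1ccccc1 | intermediate
14 | methyl 2,4-dihydroxy-3,5-bis(3-methylbut-2-enyl)-6-(2-phenylethyl)benzoate | COC(=O)c1c(O)c(CC=C(C)C)c(O)c(CC=C(C)C)c1CCc1ccccc1 | target

## Step count and least certain steps

Total: 6 steps. Longest linear sequence: 5 steps (steps 1, 2, 3, 5, 6); step 4 is a one-step side branch.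

Step 5 (key step). Bond formation between the two fully substituted pyrone termini and a trisubstituted ketene acetal may be too slow. In that case 9 would be lost by thermal oxygen-to-carbon silyl migration or protodesilylation, conjugate addition at C6 could stop without ring closure, or the nucleophile could attack the acetyl group or C4 with loss of acetate. The fallback moves the introduction of the C5 prenyl group to the end. Setting out from 6, the cycloaddition is run with the unsubstituted 1,1-bis(trimethylsilyloxy)ethene F1 (from trimethylsilyl acetate, LiN(iPr)2 and Me3SiCl), whose CH2 terminus reaches C6 with far less strain. This should give methyl 2-acetoxy-4-hydroxy-3-(3-methylbut-2-enyl)-6-(2-phenylethyl)benzoate F2. K2CO3 in methanol then gives methyl 2,4-dihydroxy-3-(3-methylbut-2-enyl)-6-(2-phenylethyl)benzoate F3. One equivalent of NaH should deprotonate the C4 hydroxyl, which is not hydrogen-bonded to the ester. Ortho C-prenylation of this phenoxide with prenyl bromide in toluene at C5, the only unsubstituted ring carbon, returns to the route at 14.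

Step 2. A second allylation at C3 to the 3,3-diprenyl dione, O-allylation that fails to equilibrate, or attack at the tertiary allyl terminus could erode the yield of the linear mono-C-prenyl product, because the product is as acidic as the substrate. The fallback builds the prenyl group into the three-carbon unit. Diethyl malonate is alkylated with prenyl bromide (NaOEt, EtOH) to diethyl 2-(3-methylbut-2-enyl)malonate F4. Saponification (KOH, aqueous EtOH, acidification at 0 °C) gives 2-(3-methylbut-2-enyl)malonic acid F5, and oxalyl chloride with catalytic DMF gives 2-(3-methylbut-2-enyl)malonyl dichloride F6. Condensation of F6 with 1 under an argon sweep, as in step 1, gives 5; the fallback sets out from 1 and returns at 5. It is the second choice because it exposes a prenyl group to hydrogen chloride.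

Step 1. Acylation of 3 by a second molecule of 2, reaction through the γ-enol of 1, or self-condensation of 2 could give fused or oligomeric by-products, because both partners are polyfunctional. The fallback separates the two acylations. Setting out from 1, soft enolization (MgCl2, Et3N) and C-acylation with methyl 3-chloro-3-oxopropanoate gives dimethyl 3-oxo-2-(3-phenylpropanoyl)pentanedioate F7. Heating F7 with 1,8-diazabicyclo[5.4.0]undec-7-ene in toluene lactonizes the ketone enol onto the terminal ester with loss of methanol and returns to the route at 3.

Step 4. C-silylation of the dianion, or hydrolysis of the product during isolation, could lower the purity of 9, because the enediolate is ambident and 9 is moisture-sensitive. The fallback goes through the mono-anion of a silyl ester. Setting out from 7, hexamethyldisilazane gives trimethylsilyl 5-methylhex-4-enoate F8, which is distilled. Deprotonation of F8 with LiN(iPr)2 at −78 °C and trapping with Me3SiCl, which for a silyl ester enolate goes to oxygen, returns to the route at 9.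

## Further compounds

F1 | step 5 | 1,1-bis(trimethylsilyloxy)ethene | C=C(O[Si](C)(C)C)O[Si](C)(C)C
F2 | step 5 | methyl 2-acetoxy-4-hydroxy-3-(3-methylbut-2-enyl)-6-(2-phenylethyl)benzoate | COC(=O)c1c(OC(C)=O)c(CC=C(C)C)c(O)cc1CCc1ccccc1
F3 | step 5 | methyl 2,4-dihydroxy-3-(3-methylbut-2-enyl)-6-(2-phenylethyl)benzoate | COC(=O)c1c(O)c(CC=C(C)C)c(O)cc1CCc1ccccc1
F4 | step 2 | diethyl 2-(3-methylbut-2-enyl)malonate | CCOC(=O)C(CC=C(C)C)C(=O)OCC
F5 | step 2 | 2-(3-methylbut-2-enyl)malonic acid | CC(C)=CCC(C(=O)O)C(=O)O
F6 | step 2 | 2-(3-methylbut-2-enyl)malonyl dichloride | CC(C)=CCC(C(=O)Cl)C(=O)Cl
F7 | step 1 | dimethyl 3-oxo-2-(3-phenylpropanoyl)pentanedioate | COC(=O)CC(=O)C(C(=O)OC)C(=O)CCc1ccccc1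
F8 | step 4 | trimethylsilyl 5-methylhex-4-enoate | CC(C)=CCCC(=O)O[Si](C)(C)C
A1 | alternative 1 | 4-diazo-7-methyl-2-(2-phenylethyl)octa-1,6-dien-3-one | C=C(CCc1ccccc1)C(=O)C(=[N+]=[N-])CC=C(C)C
A2 | alternative 1 | triisopropyl[(5-methylhex-4-en-1-yn-1-yl)oxy]silane | CC(C)=CCC#CO[Si](C(C)C)(C(C)C)C(C)C
A3 | alternative 1 | 2,4-bis(3-methylbut-2-enyl)-5-(2-phenylethyl)-3-(triisopropylsilyloxy)phenol | CC(C)=CCc1c(O)cc(CCc2ccccc2)c(CC=C(C)C)c1O[Si](C(C)C)(C(C)C)C(C)C
A4 | alternative 2 | 2,2-dimethyl-6-[1,3-bis(3-methylbut-2-enyl)-2,4-dioxo-6-phenylhexyl]-4H-1,3-dioxin-4-one | CC1(C)OC(=O)C=C(O1)C(CC=C(C)C)C(=O)C(CC=C(C)C)C(=O)CCc1ccccc1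
A5 | alternative 2 | 7-hydroxy-2,2-dimethyl-6,8-bis(3-methylbut-2-enyl)-5-(2-phenylethyl)-4H-1,3-benzodioxin-4-one | CC1(C)OC(=O)c2c(CCc3ccccc3)c(CC=C(C)C)c(O)c(CC=C(C)C)c2O1
A6 | alternative 3 | 1-chloro-3,5-bis(methoxymethoxy)-2,4-bis(3-methylbut-2-enyl)benzene | COCOc1cc(Cl)c(CC=C(C)C)c(OCOC)c1CC=C(C)C
A7 | alternative 3 | 2-phenylethylmagnesium bromide | Br[Mg]CCc1ccccc1
A8 | alternative 3 | methyl chloroformate | COC(=O)Cl
A9 | alternative 3 | methyl 2,4-bis(methoxymethoxy)-3,5-bis(3-methylbut-2-enyl)-6-(2-phenylethyl)benzoate | COC(=O)c1c(OCOC)c(CC=C(C)C)c(OCOC)c(CC=C(C)C)c1CCc1ccccc1
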